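## Analysis of the target

3,4,6-Tribromoindole is a flat, achiral 1H-indole in which a benzene ring (ring A, C3a to C7a) is fused to a pyrrole ring (ring B, N1, C2, C3). Bromine sits on C3 of ring B and on C4 and C6 of ring A. There is no stereocentre, so the synthesis is purely a problem of regiochemistry: three of the six ring C–H positions must carry bromine while C2, C5 and C7 stay untouched. The three positions are unequal. C3 is the innately nucleophilic enamine carbon and takes up electrophilic bromine easily. C6 cannot be brominated selectively on an indole, but a commercial indole already carries bromine there. C4 is the least accessible benzenoid position, reached neither by electrophilic substitution nor, with other aryl bromides present, by lithiation. The sensitive elements are the free N–H 3-bromoindole unit, which is prone to over-halogenation at C2 and to decomposition in acid and light, and the aryl C–Br bonds, which exclude zerovalent palladium, organolithium reagents and dissolving metals once they are in place. The plan rests on the peri relationship between C3 and C4: a donor atom attached through one carbon to C3 lies within reach of the C4–H bond. A formyl group on C3 can therefore steer a metal to C4, and because it occupies exactly the position of the third bromine, it can afterwards be exchanged for that bromine by oxidation and ipso substitution.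

## Retrosynthetic reasoning

The last bond made is C3–Br of target 13. It is cut first because the free N–H 3-bromoindole is the most fragile array in the molecule and because C3 is the one position whose substituent can be exchanged by ipso attack. The cut leads to the C3 carboxylic acid 11 and to 6 as the bromine source. The electron-rich indole should take up bromine at the carbon that bears the carboxyl group to give the non-aromatic acid 12, which can regain aromaticity only by decarboxylation. What is gained is a carbon substituent at C3, the handle needed further back. The forward reaction has to stop after one equivalent of 6 so that C2 is not attacked.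

The N–H of 11 is traced back to the N-sulfonyl acid 10 by cutting an N–S bond. The sulfonyl group has to be gone before the last step, since ipso substitution at C3 needs the nucleophilicity of the unprotected ring, but it should still be present during the two preceding oxidative operations. The forward reaction is a basic hydrolysis that must cleave N–S without touching the two aryl bromides.

Acid 10 is derived from aldehyde 9 by adjusting the oxidation level of the C3 carbon; no skeletal bond is cut. The carboxyl group is what the ipso exchange requires, the formyl group is what the preceding C–H functionalisation requires, and a Pinnick oxidation links the two. Oxidising the N-sulfonyl compound, not the free indole, keeps the ring deactivated towards the electrophilic chlorine that the oxidant releases and keeps the aldehyde a normal electrophile.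

The C4–Br bond of 9 is the strategic cut; it leads to the monobromide 5 and again to 6. The cut is placed here because 5 offers, through its C3 formyl group, a directing element for exactly this C–H bond, while the sulfonyl and formyl groups together make the ring inert to 6 on its own. In the forward direction the formyl group of 5 is to condense reversibly with a catalytic aromatic amino acid to give imine 7. Its nitrogen and carboxylate hold divalent palladium over the peri C4–H bond, metalation and bromine transfer from 6 give imine 8, and hydrolysis returns the aldehyde as 9. An aliphatic α-amino acid would be degraded oxidatively by 6, so an aromatic amino acid with a blocked para position is planned as the carrier. The reaction has to prefer C4 over C2 and must leave the C6–Br bond alone; the latter follows from a cycle that never passes through zerovalent palladium.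

Sulfonamide 5 is cut at the N–S bond into aldehyde 3 and sulfonyl chloride 4. The sulfonyl group is introduced only after formylation, because it would shut down the electrophilic substitution that installs the formyl group. Its tasks afterwards are to lower the nucleophilicity of the ring towards 6 and to crowd C2.

Aldehyde 3 is cut at the C3–CHO bond, which leads via iminium salt 2 to commercial 1 by a Vilsmeier–Haack formylation at the innately reactive C3. Compound 1 already carries the C6 bromine, the one halogen that no reaction on the indole nucleus would place selectively, so nothing is left to disconnect.

## Alternatives that were turned down

Alternative 1: Ring A is built instead of functionalised. The C3a–C7a and C4–C5 bonds are cut, which leads to a 2-amidofuran with a tethered bromoalkene, tert-butyl N-(4-bromofuran-2-yl)-N-[(E)-4-bromobut-3-en-1-yl]carbamate (A1). On heating, the furan would act as diene and the vinyl bromide as dienophile in an intramolecular [4+2] cycloaddition that closes the carbocycle and the five-membered nitrogen ring together. Nitrogen-assisted opening of the oxygen bridge and dehydration would then give the arene tert-butyl 4,6-dibromoindoline-1-carboxylate (A2).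
- For: both ring A bromines are fixed by the connectivity of A1, so no C–H selectivity question arises, and no transition metal is needed.
- Against: A1 is itself a multistep compound. Its amidofuran part must come from a Curtius rearrangement of a brominated furoic acid and is sensitive to acid and air. An unactivated vinyl bromide is a sluggish dienophile, and at the temperatures required the bridged adduct can aromatise by dehydrobromination instead of dehydration, which would delete the C4 bromine. After A2 the carbamate must still be removed, the indoline dehydrogenated and C3 brominated.
- Comparison: on regiochemical certainty in ring A this route is stronger than the chosen one, but it is roughly twice as long and its key step has its own chemoselectivity problem. The chosen strategy buys rings A and B complete, with C6 already brominated, and spends one directed step on C4.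

Alternative 2: Ring B is closed at the C2=C3 bond. The precursor is the benzylic phosphonium salt [(2,4-dibromo-6-formamidophenyl)methyl]triphenylphosphonium bromide (A3). An alkoxide base would generate the benzylic ylide, which adds to the formamide carbonyl; loss of the phosphine oxide gives 4,6-dibromo-1H-indole (A4), and bromination of A4 at C3 with 6 would finish 13.
- For: every step is classical, the two ring A bromines are placed on a benzene precursor, the last bromination occurs at the innately reactive position, and no precious metal is used.
- Against: the arene behind A3 must carry both bromines meta to nitrogen, against the ortho/para direction of an amino group. It can only be reached through a temporary second amino group that is later removed by diazotisation, followed by benzylic bromination between two ortho substituents, phosphonium formation, nitro reduction and formylation. A formamide is also a poor electrophile for a semi-stabilised benzylic ylide, so the closure needs forcing conditions.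
- Comparison: the certainty of the bromine pattern is at least as good as in the chosen route, but the sequence would run to eight or nine steps against six. The chosen route draws the same certainty for C3 and C6 from commercial 1 and concentrates its risk in one catalytic step.

Alternative 3: The N1–C2 and C3–Br bonds are made in one operation. The precursor is the ortho-alkynyl sulfonanilide N-{3,5-dibromo-2-[(trimethylsilyl)ethynyl]phenyl}-4-methylbenzenesulfonamide (A5). A copper bromide salt would activate the alkyne, the sulfonamide nitrogen would add in a 5-endo closure of ring B, and the C3–copper intermediate would be converted into the C3–Br bond to give 3,4,6-tribromo-1-tosyl-2-(trimethylsilyl)indole (A6).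
- For: one step forms ring B and the third bromine, and the ring A pattern is again fixed in the arene.
- Against: A5 requires iodination of its aniline precursor ortho and not para to nitrogen, then a Sonogashira coupling at a position flanked by two ortho substituents, with zerovalent palladium in the presence of two aryl bromides. The silyl group on C2 of A6 is exposed to bromodesilylation under the cyclisation conditions, which would put a fourth bromine on C2. Two groups, on nitrogen and on C2, have to be removed from the sensitive tribromide at the end.
- Comparison: in step count this route is about as short as the chosen one, and it is more convergent. The chosen strategy offers in exchange that zerovalent palladium never meets an aryl bromide, that C2 is never functionalised, and that the labile C3 bromide is introduced in the last operation and is not carried through deprotections.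

Key step: step 3

Remark: the amino acid catalyst of step 3 is 2-amino-5-chlorobenzoic acid (Nc1ccc(Cl)cc1C(=O)O); palladium-bound species of the catalytic cycle and sodium salts formed by simple deprotonation are treated as forms of the numbered compounds and carry no numbers of their own.

## Route

Step 1
Reactants: 1 6-bromo-1H-indole
Product: 3 6-bromo-1H-indole-3-carbaldehyde, via iminium chloride 2 (not isolated)
Conditions: POCl3 (1.2 equiv), DMF, 0 °C to 40 °C; then aq. NaOH, 0 °C to 90 °C (brief)
Reagents that add atoms: N,N-dimethylformamide, CN(C)C=O; water, O
Why: Vilsmeier–Haack formylation: the chloroiminium ion formed from DMF and POCl3 attacks C3, the most nucleophilic position of the indole, to give iminium salt 2, which aqueous base hydrolyses to the aldehyde. The C6 bromine deactivates the ring only mildly and is inert under these conditions.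

Step 2
Reactants: 3 6-bromo-1H-indole-3-carbaldehyde; 4 4-toluenesulfonyl chloride
Product: 5 6-bromo-1-(4-methylbenzenesulfonyl)-1H-indole-3-carbaldehyde
Conditions: NaH, THF, 0 °C; then TsCl, 0 °C to rt
Reagents that add atoms: none
Why: N-sulfonylation of a vinylogous formamide whose N–H is acidified by the C3 formyl group; the sodium salt should react cleanly at nitrogen with the sulfonyl chloride.

Step 3
Reactants: 5 6-bromo-1-(4-methylbenzenesulfonyl)-1H-indole-3-carbaldehyde; 6 N-bromosuccinimide
Product: 9 4,6-dibromo-1-(4-methylbenzenesulfonyl)-1H-indole-3-carbaldehyde, via transient imine 7 (not isolated), via C4-brominated imine 8 (not isolated)
Conditions: Pd(OAc)2 (10 mol %), 2-amino-5-chlorobenzoic acid (40 mol %), NBS (1.2 equiv), CF3CO2H (5 equiv), ClCH2CH2Cl, 60 °C, dark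
Reagents that add atoms: none
Why: Transient-directing-group C–H halogenation of an aromatic aldehyde, a known reaction type for indole-3-carbaldehydes and benzaldehydes. The amino acid condenses reversibly with the formyl group of 5 to give imine 7, whose nitrogen and carboxylate bind divalent palladium as a six-membered chelate and place the metal next to the peri C4–H bond. Carboxylate-assisted concerted metalation–deprotonation there gives a six-membered palladacycle fused to the chelate ring; acid-activated 6 oxidises it to a tetravalent palladium bromide, C4–Br reductive elimination gives imine 8 and returns divalent palladium, and the water released in the condensation hydrolyses 8 to 9 and frees the amine. No ring and no stereocentre is formed in the product. The selectivity needed is C4 over C2: the wide exocyclic angles of the five-membered ring put the C2–H bond out of reach of a strain-free five-membered palladacycle, whereas the peri geometry fits the six-membered one, and the N-sulfonyl group crowds C2. The sulfonyl and formyl groups together make the ring too electron-poor for uncatalysed bromination by 6 at C2, C5 or C7. Because the cycle runs between divalent and tetravalent palladium, no zerovalent palladium arises that could insert into the C6–Br bond. The para-chloro substituent of the amine blocks its most reactive ring position against 6.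

Step 4
Reactants: 9 4,6-dibromo-1-(4-methylbenzenesulfonyl)-1H-indole-3-carbaldehyde
Product: 10 4,6-dibromo-1-(4-methylbenzenesulfonyl)-1H-indole-3-carboxylic acid
Conditions: NaClO2, NaH2PO4, 2-methyl-2-butene, t-BuOH/THF/H2O, 0 °C to rt
Reagents that add atoms: sodium chlorite, [Na+].[O-]Cl=O
Why: Pinnick oxidation: chlorous acid adds to the aldehyde and fragments to the acid and HOCl, which the alkene traps. The N-sulfonyl group keeps the aldehyde electrophilic (no vinylogous amide character) and the ring inert to electrophilic chlorine; the aryl bromides and the sulfonamide should be untouched.

Step 5
Reactants: 10 4,6-dibromo-1-(4-methylbenzenesulfonyl)-1H-indole-3-carboxylic acid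
Product: 11 4,6-dibromo-1H-indole-3-carboxylic acid
Conditions: aq. NaOH (2 M), THF, 65 °C; then aq. HCl to pH 3, 0 °C
Reagents that add atoms: none
Why: Alkaline hydrolysis of an N-sulfonylindole: hydroxide attacks sulfur and expels the indolide, a good leaving group because its charge is delocalised towards the C3 carboxyl group and stabilised by two bromines. Aryl bromides do not react with hydroxide at this temperature, and cold acidification limits protodecarboxylation.

Step 6
Reactants: 11 4,6-dibromo-1H-indole-3-carboxylic acid; 6 N-bromosuccinimide
Product: 13 3,4,6-tribromo-1H-indole, via 3-bromo-3H-indole acid 12 (not isolated)
Conditions: NBS (1.0 equiv), LiOAc (10 mol %), DMF, 0 °C to rt, dark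
Reagents that add atoms: none
Why: Hunsdiecker-type ipso-bromodecarboxylation, known for electron-rich heteroaromatic acids including indole-3-carboxylic acids: bromine is delivered to C3, the enamine carbon that bears the carboxylate, to give the 3H-indole 12, which has no proton at C3 and rearomatises by losing CO2. One equivalent of 6 at low temperature should prevent subsequent bromination at C2, and the peri strain between the C3 carboxyl group and the C4 bromine is relieved on going to 12.

## Compound list

1 | 6-bromo-1H-indole | Brc1ccc2cc[nH]c2c1 | starting material
2 | N-[(6-bromo-1H-indol-3-yl)methylidene]-N-methylmethanaminium chloride | C[N+](C)=Cc1c[nH]c2cc(Br)ccc12.[Cl-] | intermediate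
3 | 6-bromo-1H-indole-3-carbaldehyde | O=Cc1c[nH]c2cc(Br)ccc12 | intermediate
4 | 4-toluenesulfonyl chloride | Cc1ccc(cc1)S(=O)(=O)Cl | starting material
5 | 6-bromo-1-(4-methylbenzenesulfonyl)-1H-indole-3-carbaldehyde | O=Cc1cn(S(=O)(=O)c2ccc(C)cc2)c2cc(Br)ccc12 | intermediate
6 | N-bromosuccinimide | O=C1CCC(=O)N1Br | starting material
7 | 2-[(E)-{[6-bromo-1-(4-methylbenzenesulfonyl)-1H-indol-3-yl]methylidene}amino]-5-chlorobenzoic acid | OC(=O)c1cc(Cl)ccc1/N=C/c1cn(S(=O)(=O)c2ccc(C)cc2)c2cc(Br)ccc12 | intermediate
8 | 2-[(E)-{[4,6-dibromo-1-(4-methylbenzenesulfonyl)-1H-indol-3-yl]methylidene}amino]-5-chlorobenzoic acid | OC(=O)c1cc(Cl)ccc1/N=C/c1cn(S(=O)(=O)c2ccc(C)cc2)c2cc(Br)cc(Br)c12 | intermediate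
9 | 4,6-dibromo-1-(4-methylbenzenesulfonyl)-1H-indole-3-carbaldehyde | O=Cc1cn(S(=O)(=O)c2ccc(C)cc2)c2cc(Br)cc(Br)c12 | intermediate
10 | 4,6-dibromo-1-(4-methylbenzenesulfonyl)-1H-indole-3-carboxylic acid | OC(=O)c1cn(S(=O)(=O)c2ccc(C)cc2)c2cc(Br)cc(Br)c12 | intermediate
11 | 4,6-dibromo-1H-indole-3-carboxylic acid | OC(=O)c1c[nH]c2cc(Br)cc(Br)c12 | intermediate
12 | 3,4,6-tribromo-3H-indole-3-carboxylic acid (racemic, transient) | OC(=O)C1(Br)C=Nc2cc(Br)cc(Br)c21 | intermediate
13 | 3,4,6-tribromo-1H-indole | Brc1cc(Br)c2c(Br)c[nH]c2c1 | target

Total step count: 6. Longest linear sequence: 6 steps (1 to 13).

## Least certain steps

Step 3 (key step). The most likely failures concern site selectivity and turnover. Palladation could stray to C2 through the alternative five-membered palladacycle. Acid-activated 6 could brominate the substrate or the catalyst amine without palladium. The condensation of a weakly nucleophilic aniline with a deactivated aldehyde could be too slow to keep the cycle running, so that conversion stalls. The fallback sets out from 3 and comes back at 9. Electrophilic thallation of the free indole aldehyde 3 with Tl(O2CCF3)3 in CF3CO2H, in which the formyl oxygen delivers trivalent thallium to the peri position, should give (6-bromo-3-formyl-1H-indol-4-yl)thallium bis(trifluoroacetate) F1. Exchange of thallium for bromine with CuBr2 in DMF would give 4,6-dibromo-1H-indole-3-carbaldehyde F2, and N-sulfonylation of F2 with 4 (NaH, THF) leads to 9. This replaces catalytic palladation by a stoichiometric main-group metalation and requires the precautions appropriate to thallium salts.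

Step 6. The most likely failure is loss of control over the electrophile. Ipso attack at C3 may be slowed by the peri C4 bromine, so that bromination continues at C2 once the first product has formed, or the acid released may degrade the N–H 3-bromoindole. The fallback sets out from 11 and comes back at 13. Thermal protodecarboxylation of 11 in hot acetic acid, in which protonation at C3 precedes loss of the carboxyl group, should give 4,6-dibromo-1H-indole F3. Electrophilic bromination of F3 at the now free, innately reactive C3 with one equivalent of 6 in DMF at 0 °C then gives 13. The ipso substitution is thus replaced by a two-stage removal and re-functionalisation at C3.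

Step 5. The most likely failure is incomplete N–S cleavage, because under the basic conditions the substrate is a carboxylate anion and a poorer partner for hydroxide, together with partial loss of the carboxyl group if the mixture is heated harder or acidified warm. The fallback sets out from 9 and comes back at 11 by changing the order of operations. The sulfonyl group is hydrolysed at the aldehyde stage (aq. NaOH, THF, rt), where the C3 formyl group makes the indolide a far better leaving group and no carboxyl group is present, to give 4,6-dibromo-1H-indole-3-carbaldehyde F4 (the same substance as F2). Pinnick oxidation of F4 (NaClO2, NaH2PO4, large excess of 2-methyl-2-butene) then gives 11.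

Steps 1, 2 and 4 are routine operations on this substrate class and carry little risk.

## Further compounds

F1 | step 3 | (6-bromo-3-formyl-1H-indol-4-yl)thallium bis(trifluoroacetate) | O=Cc1c[nH]c2cc(Br)cc([Tl](OC(=O)C(F)(F)F)OC(=O)C(F)(F)F)c12
F2 | step 3 | 4,6-dibromo-1H-indole-3-carbaldehyde | O=Cc1c[nH]c2cc(Br)cc(Br)c12
F3 | step 6 | 4,6-dibromo-1H-indole | Brc1cc(Br)c2cc[nH]c2c1
F4 | step 5 | 4,6-dibromo-1H-indole-3-carbaldehyde | O=Cc1c[nH]c2cc(Br)cc(Br)c12
A1 | alternative 1 | tert-butyl N-(4-bromofuran-2-yl)-N-[(E)-4-bromobut-3-en-1-yl]carbamate | CC(C)(C)OC(=O)N(CC/C=C/Br)c1cc(Br)co1
A2 | alternative 1 | tert-butyl 4,6-dibromoindoline-1-carboxylate | CC(C)(C)OC(=O)N1CCc2c(Br)cc(Br)cc21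
A3 | alternative 2 | [(2,4-dibromo-6-formamidophenyl)methyl]triphenylphosphonium bromide | O=CNc1cc(Br)cc(Br)c1C[P+](c1ccccc1)(c1ccccc1)c1ccccc1.[Br-]
A4 | alternative 2 | 4,6-dibromo-1H-indole | Brc1cc(Br)c2cc[nH]c2c1
A5 | alternative 3 | N-{3,5-dibromo-2-[(trimethylsilyl)ethynyl]phenyl}-4-methylbenzenesulfonamide | Cc1ccc(cc1)S(=O)(=O)Nc1cc(Br)cc(Br)c1C#C[Si](C)(C)C
A6 | alternative 3 | 3,4,6-tribromo-1-tosyl-2-(trimethylsilyl)indole | Cc1ccc(cc1)S(=O)(=O)n1c([Si](C)(C)C)c(Br)c2c(Br)cc(Br)cc21
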